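**Retrosynthetic overview**

- Ring numbering used throughout: C1 = C(Cl)CH3, C2 = CH2, C3 = C(CH3)(C7H=C8HBr), C4 = CHBr, C5 = CH2, C6 = CHCl. The strategy rests on the adjacent stereocentres C3 (quaternary) and C4 of the cyclohexane ring C1–C6: the bonds C3–C7 and C4–C5 stand as an anti addition across a C3=C4 alkenylboron unit, with boron later exchanged for bromine with inversion.
- Target ⇐ syn-dichlorination of the C1=C6 alkene ⇐ invertive bromination of a C4 boronate ⇐ ring-closing metathesis at C1=C6. The only ring (C1–C6) is closed after the key step.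
- Acyclic diene boronate ⇐ three-component conjunctive coupling: allyl (C5, C6) shifts from boron to C4 and palladium delivers the bromovinyl group (C7=C8) to C3 of an (E)-alkenyl pinacol boronate.
- Alkenyl boronate ⇐ methylalumination/borylation of 2-methylpent-1-en-4-yne ⇐ methallyl chloride + ethynylmagnesium bromide. (E)-1-Bromo-2-iodoethene ⇐ acetylene + IBr. Allyllithium ⇐ allyltributylstannane.

Key step: step 4

Assumption: (Rp,Rp)-MandyPhos is taken as the ligand antipode that places palladium on the re face of C3 of the borate; if a pilot run shows the opposite sense, the (Sp,Sp) antipode is used with nothing else changed.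

**Route**

Step 1
Reactants: 1 methallyl chloride (3-chloro-2-methylprop-1-ene); 2 ethynylmagnesium bromide
Product: 3 2-methylpent-1-en-4-yne
Conditions: 2 (1.5 equiv), CuCl (5 mol%), THF, 0 °C → 50 °C; water washes to remove THF, fractional distillation
Reagents that add atoms: none
Why: Copper-catalysed coupling of the alkynyl Grignard reagent with the allylic chloride (allylic substitution) should give the skipped enyne, and since both ends of the methallyl unit are equivalent CH2 groups, direct and transposed attack lead to the same product.

Step 2
Reactants: 3 2-methylpent-1-en-4-yne; 4 2-isopropoxy-4,4,5,5-tetramethyl-1,3,2-dioxaborolane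
Product: 6 2-[(1E)-2,4-dimethylpenta-1,4-dien-1-yl]-4,4,5,5-tetramethyl-1,3,2-dioxaborolane, via alkenylalane 5 (not isolated)
Conditions: AlMe3 (2 equiv), Cp2ZrCl2 (20 mol%), CH2Cl2, 0 °C → rt; then 4 (3 equiv), 0 °C → rt; aqueous work-up
Reagents that add atoms: trimethylaluminium, C[Al](C)C
Why: Zirconium-catalysed methylalumination (Negishi carboalumination) adds CH3 and aluminium syn across the terminal alkyne with aluminium at the terminus (the 1,1-disubstituted alkene is inert to it), and the alkenyl group then passes from aluminium to the alkoxyboronate with retention, so boron ends cis to the new methyl, the (E) geometry that later fixes the C3/C4 relationship.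

Step 3
Reactants: 7 acetylene; 8 iodine monobromide
Product: 9 (E)-1-bromo-2-iodoethene
Conditions: 8 in 48% aq. HBr, 0 °C, stream of 7
Reagents that add atoms: none
Why: Electrophilic anti addition of I–Br across the triple bond through a bridged iodonium ion should give the trans (E) dihaloethene, a known preparation.

Step 4
Reactants: 6 (E)-alkenyl pinacol boronate; 9 (E)-1-bromo-2-iodoethene; 10 allyltributylstannane
Product: 13 2-[(4R,5R)-5-[(E)-2-bromoethenyl]-5,7-dimethylocta-1,7-dien-4-yl]-4,4,5,5-tetramethyl-1,3,2-dioxaborolane, via allyllithium 11 (not isolated), via lithium allylborate 12 (not isolated)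
Conditions: 10, n-BuLi, THF, −78 °C; 6, −78 → 0 °C; evaporate, pentane rinse; then Pd(OAc)2 (3 mol%), (Rp,Rp)-MandyPhos [1,1′-bis(diphenylphosphino)-2,2′-bis(α-dimethylaminobenzyl)ferrocene] (3.6 mol%), KOTf (2 equiv), 9 (1.5 equiv), THF, 40 °C
Reagents that add atoms: none
Why: Proposed new method: Transmetalation of 10 with n-BuLi gives halide-free allyllithium 11, which adds to the boron of 6 to form borate 12. Zerovalent palladium inserts into the C–I bond of 9 (much faster than into C–Br), KOTf removes iodide as KI, and the cationic bromovinyl complex of divalent palladium binds the borate-activated C3=C4 bond; allyl then shifts from boron to C4 anti to palladium, palladium takes up C3, and reductive elimination joins C3 to C7 with retention of the (E)-bromoalkene. The closest known reaction type is the enantioselective palladium-catalysed conjunctive cross-coupling of alkenylboron ate complexes with aryl and alkenyl electrophiles, which has not been shown for a β,β-disubstituted alkenyl boronate ending in a quaternary carbon or for allyl as the migrating group. No ring is closed in this step. C3 and C4 are set together: their relative configuration follows from anti addition across the (E)-alkene (boron cis to the C3 methyl, from step 2) and their absolute configuration from the chiral bisphosphine, which must place palladium on the re face of C3 so that allyl reaches the si face of C4. The step needs the metallate shift to outrun direct transfer of allyl or alkenyl from boron to palladium and reductive elimination at the tertiary C3 to outrun β-hydride elimination; the electron-rich dialkyl-substituted alkenylborate π bond of the substrate, the iodide-free cationic palladium on a wide-bite-angle chelate and the excess of 9 (which keeps zerovalent palladium off the C–Br bonds of 13) are relied on for this.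

Step 5
Reactants: 13 acyclic diene boronate
Product: 14 2-[(1R,6R)-6-[(E)-2-bromoethenyl]-4,6-dimethylcyclohex-3-en-1-yl]-4,4,5,5-tetramethyl-1,3,2-dioxaborolane
Conditions: second-generation Grubbs catalyst RuCl2(=CHPh)(H2IMes)(PCy3) (5 mol%), CH2Cl2 (0.01 M), 40 °C
Reagents that add atoms: none
Why: Ring-closing metathesis between the monosubstituted allyl alkene and the 1,1-disubstituted methallyl alkene should close the six-membered ring at C1=C6 with loss of ethene, while the bromoalkene, electron-poor and attached to the quaternary C3, should stay out of the catalytic cycle and neither stereocentre is touched.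

Step 6
Reactants: 14 cyclohexenyl boronate (boron trans to the bromovinyl group)
Product: 16 (4S,5S)-4-bromo-5-[(E)-2-bromoethenyl]-1,5-dimethylcyclohex-1-ene, via lithium arylborate 15 (not isolated)
Conditions: 3,5-(CF3)2C6H3Li (1.2 equiv, from 3,5-(CF3)2C6H3Br and n-BuLi), THF, −78 °C; then NBS (1.5 equiv), THF, −78 °C → rt
Reagents that add atoms: N-bromosuccinimide, O=C1CCC(=O)N1Br
Why: The electron-poor aryllithium adds to boron to give borate 15, whose C4–B bond is attacked by NBS from the rear (SE2 with inversion), the known stereoinvertive bromination of secondary alkyl pinacol boronate complexes, which should turn the C4 boronate into the C4 bromide cis to the bromovinyl group while the aryl group stays on boron.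

Step 7
Reactants: 16 bromocyclohexene
Product: 17 (1S,2S,4R,5S)-2-bromo-1-[(E)-2-bromoethenyl]-4,5-dichloro-1,5-dimethylcyclohexane (target; Br, both Cl and the bromovinyl group on one ring face, both methyls on the other)
Conditions: PhSeSePh (5 mol%), BnEt3NCl (3 equiv), N-fluoropyridinium tetrafluoroborate (1.3 equiv), Me3SiCl (2 equiv), 2,6-lutidine N-oxide (1 equiv), MeCN, rt
Reagents that add atoms: benzyltriethylammonium chloride, [Cl-].CC[N+](CC)(CC)Cc1ccccc1; chlorotrimethylsilane, C[Si](C)(C)Cl
Why: Proposed new method: the closest known reaction type is the PhSeSePh-catalysed syn-dichlorination of cyclic and acyclic 1,2-disubstituted alkenes, not yet shown for a trisubstituted alkene that must give a tertiary chloride; PhSeCl3 formed in situ should add anti across C1=C6 from the less hindered face (opposite to the C4 bromine and the C3 bromovinyl group) with chloride entering at the tertiary C1, and chloride should then displace the tetravalent selenium group at the secondary C6 with inversion, so that both chlorines end cis to each other and on the face of bromine and bromovinyl, which sets C1 and C6.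

**Compound list**

1 | 3-chloro-2-methylprop-1-ene (methallyl chloride) | CC(=C)CCl | starting material
2 | ethynylmagnesium bromide | C#C[Mg]Br | starting material
3 | 2-methylpent-1-en-4-yne | CC(=C)CC#C | intermediate
4 | 2-isopropoxy-4,4,5,5-tetramethyl-1,3,2-dioxaborolane | CC(C)OB1OC(C)(C)C(C)(C)O1 | starting material
5 | [(1E)-2,4-dimethylpenta-1,4-dien-1-yl]dimethylalane | CC(=C)C/C(C)=C/[Al](C)C | intermediate
6 | 2-[(1E)-2,4-dimethylpenta-1,4-dien-1-yl]-4,4,5,5-tetramethyl-1,3,2-dioxaborolane | CC(=C)C/C(C)=C/B1OC(C)(C)C(C)(C)O1 | intermediate
7 | acetylene (ethyne) | C#C | starting material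
8 | iodine monobromide | BrI | starting material
9 | (E)-1-bromo-2-iodoethene | Br/C=C/I | intermediate
10 | allyltributylstannane | C=CC[Sn](CCCC)(CCCC)CCCC | starting material
11 | allyllithium | [Li]CC=C | intermediate
12 | lithium allyl[(1E)-2,4-dimethylpenta-1,4-dien-1-yl](pinacolato)borate | [Li+].CC(=C)C/C(C)=C/[B-]1(CC=C)OC(C)(C)C(C)(C)O1 | intermediate
13 | 2-[(4R,5R)-5-[(E)-2-bromoethenyl]-5,7-dimethylocta-1,7-dien-4-yl]-4,4,5,5-tetramethyl-1,3,2-dioxaborolane | C=CC[C@@H](B1OC(C)(C)C(C)(C)O1)[C@](C)(/C=C/Br)CC(C)=C | intermediate
14 | 2-[(1R,6R)-6-[(E)-2-bromoethenyl]-4,6-dimethylcyclohex-3-en-1-yl]-4,4,5,5-tetramethyl-1,3,2-dioxaborolane | CC1=CC[C@@H](B2OC(C)(C)C(C)(C)O2)[C@](C)(/C=C/Br)C1 | intermediate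
15 | lithium [3,5-bis(trifluoromethyl)phenyl][(1R,6R)-6-[(E)-2-bromoethenyl]-4,6-dimethylcyclohex-3-en-1-yl](pinacolato)borate | [Li+].CC1=CC[C@@H]([B-]2(c3cc(cc(c3)C(F)(F)F)C(F)(F)F)OC(C)(C)C(C)(C)O2)[C@](C)(/C=C/Br)C1 | intermediate
16 | (4S,5S)-4-bromo-5-[(E)-2-bromoethenyl]-1,5-dimethylcyclohex-1-ene | CC1=CC[C@H](Br)[C@](C)(/C=C/Br)C1 | intermediate
17 | (1S,2S,4R,5S)-2-bromo-1-[(E)-2-bromoethenyl]-4,5-dichloro-1,5-dimethylcyclohexane | C[C@]1(Cl)C[C@@](C)(/C=C/Br)[C@@H](Br)C[C@H]1Cl | target

**Step count and risks**

Total step count: 7. Longest linear sequence: 6 steps (1, 2, 4, 5, 6, 7); step 3 is a one-step branch.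

Steps most likely to fail:

1. Step 4 (Proposed new method). Direct transfer of the allyl or alkenyl group from boron to palladium (plain cross-coupling) may outrun binding of the trisubstituted C3=C4 bond. The tertiary alkylpalladium may also lose a β-hydrogen before reductive elimination, or the ligand may discriminate the two alkene faces poorly. A bulkier diol on boron would be the first adjustment inside the method.
 Fallback by known chemistry, setting out from enyne 3 and returning to the route at bromocyclohexene 16:
 - 3 is methylaluminated as in step 2 and alane 5 is trapped (after n-BuLi) with paraformaldehyde to give the allylic alcohol (E)-3,5-dimethylhexa-2,5-dien-1-ol F1.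
 - Sharpless epoxidation (Ti(OiPr)4, L-(+)-diethyl tartrate, t-BuOOH, CH2Cl2, −20 °C) should give the (2S,3S)-epoxy alcohol F2.
 - Et2AlC≡CSiMe3 (toluene, 0 °C) should open it at the fully substituted carbon with inversion, which sets C3 in the silylalkynyl diol F3.
 - NaIO4 should cleave the diol to the α-quaternary silylalkynyl aldehyde F4.
 - Allylboration with B-allyldiisopinocampheylborane made from (−)-α-pinene (re-face delivery by the usual chair model, then NaOH/H2O2) should set C4 under reagent control in the silylalkynyl homoallylic alcohol F5.
 - K2CO3/MeOH should give the ethynyl homoallylic alcohol F6.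
 - Hydrozirconation with Cp2Zr(H)Cl and an NBS quench should give the (E)-bromoethenyl homoallylic alcohol F7.
 - Appel bromination (CBr4, PPh3) should invert C4 to the acyclic dibromide F8.
 - Ring-closing metathesis with the second-generation Grubbs catalyst RuCl2(=CHPh)(H2IMes)(PCy3) should then give 16.

2. Step 7 (Proposed new method). The β-chloroalkylselenium intermediate may lose a proton toward an allylic chloride or ionise at the tertiary C1 instead of being displaced at C6, and selenium may add to the face syn to bromine.
 Fallback by known chemistry, setting out from 16 and returning at target 17: epoxidation with mCPBA (CH2Cl2, NaHCO3, 0 °C), expected on the same less hindered face, should give the epoxide 4-bromo-3-[(E)-2-bromoethenyl]-1,3-dimethyl-7-oxabicyclo[4.1.0]heptane F10. Ph3PCl2 (dichlorotriphenylphosphorane, CH2Cl2 or benzene) should then deliver chloride to the tertiary C1 and displace the oxyphosphonium group at C6, each with inversion. This is the known conversion of cyclohexene oxides into cis-1,2-dichlorides and should give 17.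

3. Step 6. Borate formation at the neopentyl-type C4 may be slow, electron transfer from the borate to NBS would pass through a C4 radical and erode the inversion, and NBS may attack the ring alkene.
 Fallback by known chemistry, setting out from boronate 14 and returning at 16: oxidation with NaBO3·4H2O (THF/H2O, rt) with retention should give the cyclohexenol (1R,6S)-6-[(E)-2-bromoethenyl]-4,6-dimethylcyclohex-3-en-1-ol F9. Appel bromination (CBr4, PPh3, CH2Cl2, 0 °C) with inversion at C4 should then give 16.

Further compounds
F1 | step 4 | (E)-3,5-dimethylhexa-2,5-dien-1-ol | CC(=C)C/C(C)=C/CO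
F2 | step 4 | [(2S,3S)-3-methyl-3-(2-methylprop-2-en-1-yl)oxiran-2-yl]methanol | OC[C@@H]1O[C@@]1(C)CC(C)=C
F3 | step 4 | (2R,3S)-3,5-dimethyl-3-[(trimethylsilyl)ethynyl]hex-5-ene-1,2-diol | OC[C@H](O)[C@](C)(C#C[Si](C)(C)C)CC(C)=C
F4 | step 4 | (2S)-2,4-dimethyl-2-[(trimethylsilyl)ethynyl]pent-4-enal | O=C[C@](C)(C#C[Si](C)(C)C)CC(C)=C
F5 | step 4 | (4R,5S)-5,7-dimethyl-5-[(trimethylsilyl)ethynyl]octa-1,7-dien-4-ol | C=CC[C@@H](O)[C@](C)(C#C[Si](C)(C)C)CC(C)=C
F6 | step 4 | (4R,5S)-5-ethynyl-5,7-dimethylocta-1,7-dien-4-ol | C=CC[C@@H](O)[C@](C)(C#C)CC(C)=C
F7 | step 4 | (4R,5S)-5-[(E)-2-bromoethenyl]-5,7-dimethylocta-1,7-dien-4-ol | C=CC[C@@H](O)[C@](C)(/C=C/Br)CC(C)=C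
F8 | step 4 | (4S,5S)-4-bromo-5-[(E)-2-bromoethenyl]-5,7-dimethylocta-1,7-diene | C=CC[C@H](Br)[C@](C)(/C=C/Br)CC(C)=C
F9 | step 6 | (1R,6S)-6-[(E)-2-bromoethenyl]-4,6-dimethylcyclohex-3-en-1-ol | CC1=CC[C@@H](O)[C@](C)(/C=C/Br)C1
F10 | step 7 | (1R,3S,4S,6S)-4-bromo-3-[(E)-2-bromoethenyl]-1,3-dimethyl-7-oxabicyclo[4.1.0]heptane | C[C@]12O[C@H]1C[C@H](Br)[C@](C)(/C=C/Br)C2
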